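After 2.50 h the elm run has 70.4% of its starting material not read as target and the cedar run 70.8%, although cedar was charged 1.56 times as much against the same reagent.

| flask | starting material | reagent | free catalyst | remark |
|---|---|---|---|---|
| elm | 0.090 M | 0.096 M | 7 mM | run made earlier |
| cedar | 0.14 M | 0.096 M | 7 mM | run made earlier |
| flask | 0.064 M | 0.0960 M | 7.0 mM |  |

| run | time / h | target / % |
|---|---|---|
| elm | 0.500 | 7.4 |
| elm | 1.00 | 13.9 |
| elm | 1.33 | 18.3 |
| elm | 2.00 | 24.9 |
| elm | 2.50 | 29.6 |
| cedar | 0.200 | 2.9 |
| cedar | 0.333 | 4.6 |
| cedar | 0.667 | 9.7 |
| cedar | 1.33 | 17.2 |
| cedar | 2.50 | 29.2 |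

(each reading ± 0.3 percentage points)

* apparent order in reagent when 30% of the starting material are converted (percent change of the rate of making target for one percent more reagent charged)

- no earlier run changes the charge of reagent; that part of a forecast is a guess

Read as first-order decay, these leftovers give two half-lives, 4.94 h in elm and 5.02 h in cedar. If reagent goes one to one with starting material, its mean level up to 30% conversion stands 1.10 times as high in elm as in cedar. The logarithm of the half-life ratio over the logarithm of that reagent ratio then reads 0.171; this is the reagent lag, an order in reagent read from two times. But the two readings differ by 0.4 percentage points against a scatter of 0.3 points, so these readings do not tell the lag from zero, and my own figure for the flask, 0.171, remains a guess.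

The forecast gives 0.1, lower than my reading, and says: “Reagent probably enters after the rate-limiting step”.

The flask gives 0.0027, below the reagent lag of 0.171.

    starting material + catalyst intermediate A ⇌ catalyst intermediate B (K = 15.0 L mol⁻¹, k = 25.8 L mol⁻¹ h⁻¹)
    reagent + free catalyst → catalyst intermediate A (k = 8000 L mol⁻¹ h⁻¹)
    catalyst intermediate A → spent catalyst (k = 0.141 h⁻¹)
    catalyst intermediate B → free catalyst + target (k = 40.8 h⁻¹)

At the charges of the flask, reagent takes up free catalyst in 0.00130 h, while catalyst intermediate A meets starting material by the forward step in 0.606 h, so capture is far quicker. After 2.00 h the flask holds 73.9% of its catalyst as catalyst intermediate A, the resting state, and 0.151% as free catalyst.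

The numbers in the tables stem from a simulated flask from invented constants, noise included.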